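**Strategy.** The route rests on disconnecting the C5–C10 bond of ring A (C1–C5, C10). The feature exploited is that the C1 ketone and the C6 aldehyde are 1,4-related through this bond, so C5 and C10 are both enol carbons and must be joined by a like-polarity coupling. Anodic oxidation of a C5=C6 methyl enol ether in methanol reverses the polarity of C5; the C10 enol of a β-keto ester attacks it, closing ring A, creating quaternary C10 and C5, and delivering C6 as its dimethyl acetal in one operation. The precursor is the C/D bicyclo[3.2.1]octane bearing, at C9, the C10 β-keto methyl ester with the gem-dimethyl enol-ether chain, a fluoride-labile ester at C7 and a silyl ether at C15.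

Key step: step 17

Remarks on the chemistry:
- Kaurane locants are used for all intermediates. The bicycle is C8 (quaternary, bears C7), C9, C11, C12, C13, with C14 as the one-carbon bridge and C15–C16 as the two-carbon bridge.
- C7 is carried as a 2-(trimethylsilyl)ethyl ester instead of a methyl ester. It can then be turned into a carboxylate without acid or hydride, which leaves the C20 methyl ester as the only reducible ester in step 19.
- The vinyl bromide (6 to 10) and the enol ether (27 to 29) are used as E/Z mixtures because both isomers converge; their SMILES carry no double-bond descriptor.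
- In step 3 the antipode of the auxiliary or the lithium-solvating additive is chosen so that C8 is formed as S.

**Step 1**
Reactants: 1 methyl 2-oxocyclopentane-1-carboxylate; 2 2-(trimethylsilyl)ethanol
Product: 3 2-(trimethylsilyl)ethyl 2-oxocyclopentane-1-carboxylate
Conditions: 2 (1.2 equiv), DMAP (cat.), toluene, reflux, removal of MeOH
Reagents that add atoms: none
Why: Transesterification of an enolisable β-keto ester (acylketene/enol pathway) should proceed readily and installs the fluoride-labile C7 ester.

**Step 2**
Reactants: 3 2-(trimethylsilyl)ethyl 2-oxocyclopentane-1-carboxylate; 4 L-valine tert-butyl ester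
Product: 5 chiral Z-enamino ester of 3 with 4
Conditions: TsOH (cat.), benzene, Dean–Stark, reflux
Reagents that add atoms: none
Why: Condensation of a β-keto ester with a primary amine should give the hydrogen-bonded enamino ester (enamine formation), which serves as the chiral template for C8.

**Step 3**
Reactants: 5 chiral enamino ester; 6 1,3-dibromopropene (E/Z)
Product: 8 2-(trimethylsilyl)ethyl (1S)-1-(3-bromoprop-2-en-1-yl)-2-oxocyclopentane-1-carboxylate, via alkylated ketimine 7 (not isolated)
Conditions: LDA, toluene, −78 °C; HMPA (1 equiv); 6, −78 → −40 °C; then aq. AcOH/NaOAc, rt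
Reagents that add atoms: water, O
Why: Chiral-enamine alkylation (lithiated amino-ester enamine, chelated by the tert-butyl ester): the auxiliary blocks one face of the aza-enolate, the allylic CH2Br of 6 is attacked from the other face to set quaternary C8 as S, and aqueous acid then cleaves the ketimine.

**Step 4**
Reactants: 8 alkylated β-keto ester
Product: 10 2-(trimethylsilyl)ethyl (1S)-1-(3-bromoprop-2-en-1-yl)-2-oxocyclopent-3-ene-1-carboxylate, via α-phenylselanyl ketone 9 (not isolated)
Conditions: LDA, THF, −78 °C; PhSeCl; then H2O2, pyridine, CH2Cl2, 0 °C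
Reagents that add atoms: none
Why: α-Selenenylation and selenoxide syn-elimination: C16 is the only enolisable carbon and the only β-hydrogens sit on C13, so the C16=C13 enone should form regiospecifically and turn C13 into a radical acceptor.

**Step 5**
Reactants: 10 bromoallyl cyclopentenone
Product: 11 2-(trimethylsilyl)ethyl 7-oxobicyclo[3.2.1]oct-3-ene-1-carboxylate (C11=C12 alkene, C15 ketone, C8 and C13 as in the target)
Conditions: Bu3SnH, AIBN, PhH, 80 °C, slow addition
Reagents that add atoms: none
Why: Vinyl radical cyclisation (tin hydride chain): the rapidly inverting C12 σ-radical from either bromide isomer adds 6-exo to the enone β-carbon C13, necessarily on the face that carries the C8 tether, so C13 is set by C8 and ring C closes.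

**Step 6**
Reactants: 11 bicyclic alkene ketone
Product: 12 C11–C12 epoxide of 11, oxirane on the face syn to the C14 bridge
Conditions: DMDO, acetone, 0 °C
Reagents that add atoms: dimethyldioxirane, CC1(C)OO1
Why: Dioxirane epoxidation (no Baeyer–Villiger competition) should occur on the convex face of the three-carbon bridge, away from the C15–C16 bridge, fixing the C12–O configuration.

**Step 7**
Reactants: 12 epoxide
Product: 13 allylic alcohol: C12–OH syn to the C14 bridge, C9=C11 alkene, C15 ketone
Conditions: LDA (4 equiv), THF, −78 → 40 °C; aq. NH4Cl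
Reagents that add atoms: none
Why: Base-mediated isomerisation of an epoxide to an allylic alcohol (syn β-elimination): with the ketone stored as its enolate, the only removable β-hydrogen is the axial H on C9 syn to oxygen (C13 is a bridgehead), so C9=C11 forms and the C12 oxygen keeps its configuration.

**Step 8**
Reactants: 13 allylic alcohol
Product: 15 C9 acetic ester: CH2CO2Me on C9 syn to the C14 bridge, C11=C12 alkene, via mixed ketene acetal 14 (not isolated)
Conditions: MeC(OMe)3, EtCO2H (cat.), xylene, 140 °C, removal of MeOH; then 1 M HCl, THF
Reagents that add atoms: trimethyl orthoacetate, CC(OC)(OC)OC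
Why: Johnson–Claisen rearrangement: the suprafacial [3,3] shift transfers the C12–O configuration to C9, placing C10 anti to C15 across C8–C9 as in the target, and delivers C10 and C20 in one step.

**Step 9**
Reactants: 15 unsaturated keto diester
Product: 16 saturated keto diester (C9–CH2CO2Me, C15 ketone)
Conditions: H2 (1 atm), 10% Pd/C, EtOAc, rt
Reagents that add atoms: none
Why: Catalytic hydrogenation of the only alkene should be clean and creates no stereocentre.

**Step 10**
Reactants: 16 saturated keto diester
Product: 18 exo-methylene ketone (C16=C17, C15 ketone), via Mannich base 17 (not isolated)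
Conditions: (CH2O)n, PhNHMe·TFA, THF, reflux
Reagents that add atoms: formaldehyde (as paraformaldehyde), C=O
Why: Mannich condensation and elimination (α-methylenation of a ketone): C16 is the only enolisable ketone position, and the exocyclic enone cannot move into the ring because C13 is a bridgehead.

**Step 11**
Reactants: 18 exo-methylene ketone
Product: 19 allylic alcohol with C15–OH endo (syn to the C9–C11–C12 bridge)
Conditions: NaBH4, CeCl3·7H2O, MeOH, −78 → −20 °C
Reagents that add atoms: none
Why: Luche 1,2-reduction: hydride should reach C15 from the less hindered exo face (C14 side), giving the endo alcohol, which is the C15 configuration of the target.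

**Step 12**
Reactants: 19 allylic alcohol
Product: 20 C15 tert-butyldimethylsilyl ether
Conditions: TBSOTf, 2,6-lutidine, CH2Cl2, −78 → 0 °C
Reagents that add atoms: tert-butyldimethylsilyl triflate, CC(C)(C)[Si](C)(C)OS(=O)(=O)C(F)(F)F
Why: Silylation of a hindered secondary alcohol; the ether prevents retro-aldol opening of ring D (C15 alkoxide next to the C7 ester) in the enolate steps.

**Step 13**
Reactants: 21 isobutyraldehyde; 22 methyl acrylate
Product: 25 methyl 4,4-dimethyl-5-oxopentanoate, via enamine 23 (not isolated), via cyclobutane amino ester 24 (not isolated)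
Conditions: pyrrolidine, toluene, Dean–Stark; 22, MeCN, reflux; then aq. AcOH
Reagents that add atoms: water, O
Why: Stork enamine Michael addition: the α,α-disubstituted enamine adds to the acrylate through its cyclobutane adduct, and hydrolysis should return the aldehyde with the C4 gem-dimethyl carbon in place.

**Step 14**
Reactants: 25 aldehyde ester; 26 (methoxymethyl)triphenylphosphonium chloride
Product: 27 methyl 6-methoxy-4,4-dimethylhex-5-enoate (E/Z)
Conditions: 26, KOtBu, THF, 0 °C; then 25, 0 °C → rt
Reagents that add atoms: none
Why: Wittig methoxymethylenation, which tolerates neopentyl aldehydes, introduces C6 as the enol ether; both geometric isomers are usable.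

**Step 15**
Reactants: 27 enol ether ester
Product: 28 N-methoxy-N-methyl-6-methoxy-4,4-dimethylhex-5-enamide
Conditions: MeNH(OMe)·HCl, iPrMgCl, THF, −20 → 0 °C
Reagents that add atoms: N,O-dimethylhydroxylamine hydrochloride, CNOC.Cl
Why: Direct ester-to-Weinreb-amide conversion via the magnesium amide keeps the acid-sensitive enol ether under basic conditions and gives an acyl donor that adds only once.

**Step 16**
Reactants: 20 silyl-protected diester; 28 Weinreb amide
Product: 29 key-step precursor: bicycle bearing at C9 the C10 β-keto methyl ester with the C2–C6 enol-ether chain (C10 epimers and enol)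
Conditions: 20, LDA, THF, −78 °C; then 28, −78 → −30 °C; aq. NH4Cl
Reagents that add atoms: none
Why: Crossed Claisen acylation of an ester enolate with a Weinreb amide: C10 is the only acidic position (C8 is quaternary), and the chelated adduct should collapse to the β-keto ester only on work-up.

**Step 17**
Reactants: 29 key-step precursor
Product: 30 ring-A-closed β-keto ester with C6 dimethyl acetal
Conditions: RVC anode, Pt cathode, undivided cell, 8 mA, 2.2 F mol−1; 0.1 M Et4NOTs, MeOH/THF (3:7), 2,6-lutidine, rt
Reagents that add atoms: methanol, CO
Why: Proposed new method: one-electron anodic oxidation of the C5=C6 enol ether, the most easily oxidised group in 29, should give a radical cation that the C10 enol of the β-keto ester attacks at C5, after which a second electron transfer from the α-methoxy C6 radical gives an oxocarbenium ion that methanol captures as the acetal; the closest known reactions are intramolecular anodic couplings of enol ether radical cations with enol-type nucleophiles and Mn(III) oxidative cyclisations of β-keto esters, neither shown for attack at a carbon next to a quaternary centre. Ring A closes 6-exo-trig with respect to C5=C6, with the C10 enol endocyclic to the new ring. At C10, which sits axially on C9, one enol face is buried over ring C, and allylic 1,3-strain keeps the in-plane C2 methylene away from quaternary C8 while the ester flanks C8, so C5 should add to the exposed face anti to C8, which is the configuration of the target. At C5 a chair transition state places the C6 substituent equatorial and trans to C9, and any epimer is corrected in step 22 through the enolisable aldehyde. The step needs oxidation of the enol ether in preference to the 1,1-disubstituted alkene and exo rather than endo closure, which the low potential of the enol ether, methoxy stabilisation at C6 and the gem-dimethyl group at C4 should secure.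

**Step 18**
Reactants: 30 cyclised acetal
Product: 31 C7 carboxylic acid with free C15–OH (β-keto methyl ester and acetal intact)
Conditions: TBAF, THF, 0 → 40 °C; aq. NH4Cl
Reagents that add atoms: none
Why: Fluoride-mediated desilylation: the 2-(trimethylsilyl)ethyl ester fragments to ethylene and the C7 carboxylate and the C15 silyl ether is cleaved in the same operation, with no acid near the acetal.

**Step 19**
Reactants: 31 hydroxy acid keto ester
Product: 32 C20 primary alcohol (C7 acid, C15–OH, C1 ketone, C6 acetal)
Conditions: LDA (3.3 equiv), THF, −78 °C; LiAlH4, −78 → 0 °C; AcOH, −78 °C, then Rochelle salt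
Reagents that add atoms: none
Why: Ketone protection as its lithium enolate (C2 is the only enolisable position) with C7 and C15 stored as carboxylate and alkoxide leaves the C20 methyl ester as the only carbonyl open to hydride reduction, and the cold acidic quench avoids retro-aldol loss of the new hydroxymethyl group.

**Step 20**
Reactants: 32 dihydroxy acid
Product: 34 7,20-lactone with C15 acetate (C1 ketone, C6 acetal), via hydroxy lactone 33 (not isolated)
Conditions: 2-chloro-1-methylpyridinium iodide, Et3N, CH2Cl2, rt; then Ac2O, DMAP, rt
Reagents that add atoms: acetic anhydride, CC(=O)OC(C)=O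
Why: Mukaiyama lactonisation: the activated C7 acyl group should be taken by the primary C20 hydroxyl in a six-membered ring (C15–OH could only give a β-lactone), and DMAP-catalysed acetylation then installs the C15 acetate.

**Step 21**
Reactants: 34 saturated keto lactone
Product: 35 C2=C3 enone (lactone, C15 acetate, C6 acetal)
Conditions: IBX, DMSO/PhF, 70 °C
Reagents that add atoms: none
Why: IBX dehydrogenation of a ketone: C2–C3 is the only position that can be desaturated because C10 and C4 are quaternary, and the masked aldehyde has no β-hydrogen.

**Step 22**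
Reactants: 35 enone acetal
Product: 36 CNP0108627.4 (target)
Conditions: PPTS, acetone/H2O (10:1), 50 °C
Reagents that add atoms: water, O
Why: Acid-catalysed acetal hydrolysis under conditions mild enough for the allylic acetate and the exo-methylene group; C5, now α to the aldehyde, can equilibrate to the equatorial-formyl configuration of the target.

**Compound list**
1 | methyl 2-oxocyclopentane-1-carboxylate | COC(=O)C1CCCC1=O | starting material
2 | 2-(trimethylsilyl)ethanol | C[Si](C)(C)CCO | starting material
3 | 2-(trimethylsilyl)ethyl 2-oxocyclopentane-1-carboxylate | O=C1CCCC1C(=O)OCC[Si](C)(C)C | intermediate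
4 | L-valine tert-butyl ester | CC(C)[C@H](N)C(=O)OC(C)(C)C | starting material
5 | tert-butyl (S)-N-{2-[2-(trimethylsilyl)ethoxycarbonyl]cyclopent-1-en-1-yl}valinate | CC(C)[C@H](NC1=C(CCC1)C(=O)OCC[Si](C)(C)C)C(=O)OC(C)(C)C | intermediate
6 | 1,3-dibromopropene (E/Z) | BrCC=CBr | starting material
7 | alkylated ketimine (C8 S, valine ester on N) | CC(C)[C@H](N=C1CCC[C@@]1(CC=CBr)C(=O)OCC[Si](C)(C)C)C(=O)OC(C)(C)C | intermediate (not isolated)
8 | 2-(trimethylsilyl)ethyl (1S)-1-(3-bromoprop-2-en-1-yl)-2-oxocyclopentane-1-carboxylate | O=C1CCC[C@@]1(CC=CBr)C(=O)OCC[Si](C)(C)C | intermediate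
9 | 3-(phenylselanyl) derivative of 8 (C16 epimers) | O=C1C([Se]c2ccccc2)CC[C@@]1(CC=CBr)C(=O)OCC[Si](C)(C)C | intermediate (not isolated)
10 | 2-(trimethylsilyl)ethyl (1S)-1-(3-bromoprop-2-en-1-yl)-2-oxocyclopent-3-ene-1-carboxylate | O=C1C=CC[C@@]1(CC=CBr)C(=O)OCC[Si](C)(C)C | intermediate
11 | 2-(trimethylsilyl)ethyl 7-oxobicyclo[3.2.1]oct-3-ene-1-carboxylate (C11=C12, C15=O) | C1[C@@H]2C=CC[C@](C2)(C(=O)OCC[Si](C)(C)C)C1=O | intermediate
12 | C11–C12 epoxide of 11, oxygen syn to the C14 bridge | C1[C@@H]2[C@H]3O[C@H]3C[C@](C2)(C(=O)OCC[Si](C)(C)C)C1=O | intermediate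
13 | allylic alcohol, C12–OH syn to the C14 bridge, C9=C11 | C1[C@@H]2[C@@H](O)C=C[C@](C2)(C(=O)OCC[Si](C)(C)C)C1=O | intermediate
14 | 1-methoxyvinyl ether of 13 | C1[C@@H]2[C@@H](OC(=C)OC)C=C[C@](C2)(C(=O)OCC[Si](C)(C)C)C1=O | intermediate (not isolated)
15 | C9-(2-methoxy-2-oxoethyl) C11=C12 keto diester, side chain syn to the C14 bridge | C1[C@@H]2C=C[C@@H](CC(=O)OC)[C@](C2)(C(=O)OCC[Si](C)(C)C)C1=O | intermediate
16 | saturated keto diester | C1[C@@H]2CC[C@@H](CC(=O)OC)[C@](C2)(C(=O)OCC[Si](C)(C)C)C1=O | intermediate
17 | C16 (N-methylanilino)methyl ketone | CN(CC1[C@@H]2CC[C@@H](CC(=O)OC)[C@](C2)(C(=O)OCC[Si](C)(C)C)C1=O)c1ccccc1 | intermediate (not isolated)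
18 | C16 methylidene C15 ketone | C=C1[C@@H]2CC[C@@H](CC(=O)OC)[C@](C2)(C(=O)OCC[Si](C)(C)C)C1=O | intermediate
19 | C15 endo allylic alcohol | C=C1[C@@H]2CC[C@@H](CC(=O)OC)[C@](C2)(C(=O)OCC[Si](C)(C)C)[C@@H]1O | intermediate
20 | C15 tert-butyldimethylsilyl ether of 19 | C=C1[C@@H]2CC[C@@H](CC(=O)OC)[C@](C2)(C(=O)OCC[Si](C)(C)C)[C@@H]1O[Si](C)(C)C(C)(C)C | intermediate
21 | isobutyraldehyde | CC(C)C=O | starting material
22 | methyl acrylate | C=CC(=O)OC | starting material
23 | 1-(2-methylprop-1-en-1-yl)pyrrolidine | CC(C)=CN1CCCC1 | intermediate (not isolated)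
24 | methyl 3,3-dimethyl-2-(pyrrolidin-1-yl)cyclobutane-1-carboxylate | COC(=O)C1CC(C)(C)C1N1CCCC1 | intermediate (not isolated)
25 | methyl 4,4-dimethyl-5-oxopentanoate | COC(=O)CCC(C)(C)C=O | intermediate
26 | (methoxymethyl)triphenylphosphonium chloride | COC[P+](c1ccccc1)(c1ccccc1)c1ccccc1.[Cl-] | starting material
27 | methyl 6-methoxy-4,4-dimethylhex-5-enoate (E/Z) | COC=CC(C)(C)CCC(=O)OC | intermediate
28 | N-methoxy-N-methyl-6-methoxy-4,4-dimethylhex-5-enamide (E/Z) | COC=CC(C)(C)CCC(=O)N(C)OC | intermediate
29 | key-step precursor: C10 β-keto methyl ester with enol-ether chain on the C/D bicycle | C=C1[C@@H]2CC[C@@H](C(C(=O)OC)C(=O)CCC(C)(C)C=COC)[C@](C2)(C(=O)OCC[Si](C)(C)C)[C@@H]1O[Si](C)(C)C(C)(C)C | intermediate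
30 | ring-A-closed β-keto ester with C6 dimethyl acetal | C=C1[C@@H]2CC[C@@H]([C@]3(C(=O)OC)C(=O)CCC(C)(C)[C@H]3C(OC)OC)[C@](C2)(C(=O)OCC[Si](C)(C)C)[C@@H]1O[Si](C)(C)C(C)(C)C | intermediate
31 | C7 acid, C15 alcohol, C20 methyl ester | C=C1[C@@H]2CC[C@@H]([C@]3(C(=O)OC)C(=O)CCC(C)(C)[C@H]3C(OC)OC)[C@](C2)(C(=O)O)[C@@H]1O | intermediate
32 | C7 acid, C15 alcohol, C20 hydroxymethyl | C=C1[C@@H]2CC[C@@H]([C@]3(CO)C(=O)CCC(C)(C)[C@H]3C(OC)OC)[C@](C2)(C(=O)O)[C@@H]1O | intermediate
33 | 7,20-lactone with free C15–OH | C=C1[C@@H]2CC[C@@H]3[C@](C2)(C(=O)OC[C@]32C(=O)CCC(C)(C)[C@H]2C(OC)OC)[C@@H]1O | intermediate (not isolated)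
34 | 7,20-lactone C15 acetate, C1 ketone, C6 acetal | C=C1[C@@H]2CC[C@@H]3[C@](C2)(C(=O)OC[C@]32C(=O)CCC(C)(C)[C@H]2C(OC)OC)[C@@H]1OC(C)=O | intermediate
35 | C2=C3 enone, C6 dimethyl acetal | C=C1[C@@H]2CC[C@@H]3[C@](C2)(C(=O)OC[C@]32C(=O)C=CC(C)(C)[C@H]2C(OC)OC)[C@@H]1OC(C)=O | intermediate
36 | CNP0108627.4 | C=C1[C@@H]2CC[C@@H]3[C@](C2)(C(=O)OC[C@]32C(=O)C=CC(C)(C)[C@H]2C=O)[C@@H]1OC(C)=O | target

**Step count.** Total: 22 steps. Longest linear sequence: 19 steps (steps 1–12, then 16–22); the side chain (steps 13–15) is made in parallel.

**Steps most likely to fail**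

1. Step 17 (Proposed new method). Bond formation at the neopentyl C5 may be too slow, so that methanol intercepts the radical cation before the C10 enol does and the chain is lost as uncyclised acetal. The fallback uses known chemistry and sets out from 29: electrolysis is replaced by chemical one-electron oxidation of the dicarbonyl partner with Mn(OAc)3·2H2O and Cu(OAc)2 in KOAc-buffered methanol. The Mn(III) enolate gives a C10-centred radical that adds 6-exo to the neutral enol ether, Cu(II) oxidises the resulting α-methoxy radical, and methanol capture leads back to the route at 30. No new compound is made.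

2. Step 7. The strong amide base may attack the C7 ester or trigger condensation of the ketone enolate before the syn-elimination is complete. The fallback sets out from 11 and bypasses the epoxide: a Schenck ene reaction (O2, hν, tetraphenylporphyrin, CH2Cl2, 0 °C) should add singlet oxygen to C12 on the exo face while removing the axial hydrogen on C9. This gives the allylic hydroperoxide F1, and triphenylphosphine reduces it to the alcohol, so that the route is rejoined at 13.

3. Step 16. Acylation of the hindered C10 enolate by the amide may be slow, so that proton exchange and enolate decomposition win. The fallback replaces acyl substitution by aldol addition and oxidation. It sets out from 27, which DIBAL at −78 °C reduces to 6-methoxy-4,4-dimethylhex-5-enal F2. The lithium enolate of 20 adds to this aldehyde at −78 °C to give the β-hydroxy ester F3, and Dess–Martin oxidation buffered with NaHCO3 gives the β-keto ester, rejoining the route at 29.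

**Further compounds**
F0 | step 17 | none | none
F1 | step 7 | allylic hydroperoxide, C12–OOH syn to the C14 bridge, C9=C11 | C1[C@@H]2[C@@H](OO)C=C[C@](C2)(C(=O)OCC[Si](C)(C)C)C1=O
F2 | step 16 | 6-methoxy-4,4-dimethylhex-5-enal (E/Z) | COC=CC(C)(C)CCC=O
F3 | step 16 | β-hydroxy ester from 20 and F2 (C10/C1 diastereomers) | C=C1[C@@H]2CC[C@@H](C(C(=O)OC)C(O)CCC(C)(C)C=COC)[C@](C2)(C(=O)OCC[Si](C)(C)C)[C@@H]1O[Si](C)(C)C(C)(C)C
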